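If each capture agent took one open intermediate, the row could lose at most the extra charge, taken as a share of the substrate charge. That was my starting point.

| setting | beta | gamma | Friday's | Saturday's | Sunday's | Thursday's | Wednesday's |
|---|---|---|---|---|---|---|---|
| substrate | 0.30 mM | 0.10 mM | 0.20 mM | 0.20 mM | 0.20 mM | 0.20 mM | 0.20 mM |
| capture agent | 0.0020 mM | 0.0020 mM | 0.00200 mM | 0.00250 mM | 0.00400 mM | 0.00600 mM | 0.0100 mM |
| catalyst | 0.20 µM | 0.20 µM | 0.20 µM | 0.20 µM | 0.20 µM | 0.20 µM | 0.20 µM |
| remark | run made earlier | run made earlier |  |  |  |  |  |
| time |  |  | 2.0 min | 2.0 min | 2.0 min | 2.0 min | 2.0 min |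

| run | time / s | open intermediate / % | product / % |
|---|---|---|---|
| beta | 12.0 | 40.3 | 4.7 |
| beta | 25.0 | 56.7 | 16.1 |
| beta | 40.0 | 56.3 | 30.6 |
| beta | 50.0 | 51.4 | 40.7 |
| beta | 60.0 | 45.9 | 48.4 |
| beta | 80.0 | 35.5 | 63.4 |
| gamma | 12.0 | 41.9 | 5.2 |
| gamma | 25.0 | 56.5 | 16.2 |
| gamma | 40.0 | 56.1 | 30.9 |
| gamma | 50.0 | 51.8 | 41.3 |
| gamma | 60.0 | 46.1 | 48.9 |
| gamma | 80.0 | 33.4 | 62.4 |

(each reading ± 0.5 percentage points)

1. amount of open intermediate at the end, in percent of the substrate charged for Friday's, Saturday's, Sunday's, Thursday's, Wednesday's, in this order
2. the shape of the row from first to last (falls, then rises / rises, then falls / hardly changes / falls all the way / rises all the way)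

- the numbers in the tables scatter by 0.5 percentage points (one standard deviation)
- "hardly changes" means that all values lie within two and a half points (for a concentration: within two and a half percent of the largest)
- no earlier run changes the charge of capture agent; that part of a forecast is a guess

At 40.0 s, beta and gamma read 56.3% and 56.1% of open intermediate, though their substrate charges were 0.30 mM and 0.10 mM. So I treated its decay to product as pseudo-first-order, with one constant k. I read k from beta as product gained per second over the mean open intermediate, between 50.0 s and 80.0 s:

k = 0.0174 s⁻¹

Beta's readings stood highest around 25.0 s to 40.0 s, so I put the capture at 40.0 s. Of open intermediate left untaken then, a share of 24.9% would still have stood at the end. I folded both facts into one number, D: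

D = (0.0100 mM − 0.00200 mM) / 0.20 mM × exp(−k × (2.0 min − 40.0 s)) = 0.99 percentage points

D is the dent: my estimate of the points the row loses from Friday's to Wednesday's, taking the extra capture agent as used up and counting what would still have survived at the end.

One number assumes one capture time, so I tried an earlier and a later one. Capture at the start gave 0.49 points. Capture at 80.0 s gave 2 points, which is below the margin of 2.5 points. So, taking the capture as over by 80.0 s, I expected the row to stay flat, though my reckoning gave the drop and not the level.

The forecast ran from 18.2% to 17.2%, with the shape hardly changes, since captured material “would mostly have decayed anyway”.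

The flasks gave 18.3%, 18.2%, 18.0%, 17.8% and 17.4%, so the shape was hardly changes.

    substrate → open intermediate (k = 0.0510 s⁻¹)
    catalyst + open intermediate → catalyst + product (k = 87000 M⁻¹ s⁻¹)
    open intermediate + capture agent → trapped intermediate (k = 140 M⁻¹ s⁻¹)

The drop from Friday's to Wednesday's was 0.9 points, against a dent of 0.99 points. Wednesday's ended with 3.59% trapped intermediate and 28% of its capture agent left. Scaled to Sunday's charge, the dent is 0.25 points, and Sunday's stood 0.3 points below Friday's.

(The readings are calculated with made-up constants, noise included.)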